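**Strategy.** Ring B of the tetralin (C1 bears the side chain, C4 the methyl, C5 the hydroxyl, C8 the carboxyl) is disconnected at C1–C2. With C8 as a diethylamide, only the adjacent benzylic C1 methylene is acidified; lateral lithiation there and displacement of a primary chloride at C2 close ring B and set C1 in one operation, the substituted peri positions C5 and C8 forcing the C1 chain and the C4 methyl pseudoaxial and therefore trans. The cyclisation substrate is an open-chain 4-methoxybenzamide carrying the whole C11–C16 chain (C16 silyl-protected) on the C1 methylene at C8a and an (R)-4-chlorobutan-2-yl arm at C4a; C4, C11 and C15 come from chiral-pool lactones and a chiral bromo alcohol.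

Key step: step 13

Remark (assumption): atom labels C1–C16 follow the tetralin numbering above; (S)-3-methyl-γ-butyrolactone 4 and the other chiral building blocks are taken as purchasable in the stated enantiomeric form.

Design notes: compounds 22 and 24 were checked against the target and carry its configuration (4R, 11S, 15R; 1S after closure). The chain is joined from two chiral-pool pieces so that C11, C15 and the C16 oxygen arrive defined. Phenol and acid are masked as allyl derivatives before the C16 ester is made, so the acylation meets a single hydroxyl and the last step is neutral.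

**Chain fragment (C1, C11–C16)**

Step 1
Reactants: 1 (S)-3-bromo-2-methylpropan-1-ol
Product: 2 (S)-(3-bromo-2-methylpropoxy)(tert-butyl)dimethylsilane
Conditions: TBSCl, imidazole, CH2Cl2, 0 °C → rt
Reagents that add atoms: tert-butyldimethylsilyl chloride, CC(C)(C)[Si](C)(C)Cl
Why: Imidazole-promoted silylation of a primary alcohol (silyl ether protection) should be clean, leaves the bromide and the methyl-bearing centre (later C15) untouched, and masks the C16 oxygen until step 16.

Step 2
Reactants: 2 (S)-(3-bromo-2-methylpropoxy)(tert-butyl)dimethylsilane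
Product: 3 [(2S)-3-{[tert-butyl(dimethyl)silyl]oxy}-2-methylpropyl]triphenylphosphonium bromide
Conditions: PPh3, iPr2NEt (0.1 equiv), MeCN, 100 °C (sealed vessel)
Reagents that add atoms: triphenylphosphine, c1ccc(cc1)P(c1ccccc1)c1ccccc1
Why: SN2 quaternisation of triphenylphosphine by the primary bromide (phosphonium salt formation) should proceed on heating despite the β-branch, the trace of amine base protecting the silyl ether from adventitious HBr, and the stereocentre is not involved.

Step 3
Reactants: 4 (S)-3-methyl-γ-butyrolactone [(4S)-4-methyloxolan-2-one]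
Product: 5 (4S)-4-methyloxolan-2-ol (lactol, both anomers)
Conditions: iBu2AlH (1.1 equiv), CH2Cl2, −78 °C; aq. potassium sodium tartrate (KNaC4H4O6)
Reagents that add atoms: none
Why: Low-temperature half-reduction of a γ-lactone with diisobutylaluminium hydride stops at the lactol, and the methyl-bearing centre (later C11) is β to the carbonyl and cannot epimerise.

Step 4
Reactants: 3 [(2S)-3-{[tert-butyl(dimethyl)silyl]oxy}-2-methylpropyl]triphenylphosphonium bromide; 5 (4S)-4-methyloxolan-2-ol
Product: 7 (2S,4Z,6R)-7-{[tert-butyl(dimethyl)silyl]oxy}-2,6-dimethylhept-4-en-1-ol, via phosphonium ylide 6 (not isolated)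
Conditions: 3 (2.5 equiv), NaN(SiMe3)2 (2.4 equiv), THF, 0 °C; then 5, −78 °C → rt
Reagents that add atoms: none
Why: Wittig olefination of the open hydroxy-aldehyde form of the lactol by the non-stabilised ylide (the excess also deprotonates the lactol) joins C13 to C14; the alkene geometry is irrelevant because the bond is saturated next, and neither methyl-bearing centre has an acidic hydrogen.

Step 5
Reactants: 7 (2S,4Z,6R)-7-{[tert-butyl(dimethyl)silyl]oxy}-2,6-dimethylhept-4-en-1-ol
Product: 8 (2S,6R)-7-{[tert-butyl(dimethyl)silyl]oxy}-2,6-dimethylheptan-1-ol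
Conditions: H2 (1 atm), platinum on carbon (5% Pt), EtOAc, rt
Reagents that add atoms: none
Why: Heterogeneous hydrogenation of the disubstituted alkene, on platinum to suppress double-bond migration through the allylic C15 centre, should give the saturated chain with both centres intact.

Step 6
Reactants: 8 (2S,6R)-7-{[tert-butyl(dimethyl)silyl]oxy}-2,6-dimethylheptan-1-ol
Product: 9 tert-butyl{[(2R,6S)-7-iodo-2,6-dimethylheptyl]oxy}dimethylsilane
Conditions: I2, PPh3, imidazole, CH2Cl2, 0 °C → rt
Reagents that add atoms: iodine, II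
Why: Appel-type (Garegg–Samuelsson) iodination converts the primary alcohol to the iodide by SN2 at C1 without touching the neighbouring C11 centre or the silyl ether.

**Arene fragment (C4 arm)**

Step 7
Reactants: 10 3-bromoanisole; 11 (S)-β-butyrolactone [(4S)-4-methyloxetan-2-one]
Product: 14 (3R)-3-(2-bromo-6-methoxyphenyl)butanoic acid, via (2-bromo-6-methoxyphenyl)lithium 12 (not isolated), via (2-bromo-6-methoxyphenyl)magnesium bromide 13 (not isolated)
Conditions: 10 (1.5 equiv), LiN(iPr)2, THF, −78 °C; MgBr2·OEt2, −78 → −40 °C; CuBr·SMe2 (10 mol%), 11, THF/Me2S, −40 → −10 °C; 1 M HCl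
Reagents that add atoms: none
Why: Directed ortho-lithiation at the position flanked by bromine and methoxy, transmetalation to the less aryne-prone Grignard reagent and copper-catalysed SN2 opening of the β-lactone at its methyl-bearing carbon (alkyl–oxygen cleavage) should give the acid; C4 is set by inversion, the (S)-lactone giving the (R)-3-arylbutanoic acid.

Step 8
Reactants: 14 (3R)-3-(2-bromo-6-methoxyphenyl)butanoic acid
Product: 15 (3R)-3-(2-bromo-6-methoxyphenyl)butan-1-ol
Conditions: BH3·SMe2, THF, 0 °C → rt; MeOH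
Reagents that add atoms: none
Why: Borane reduces the carboxylic acid chemoselectively to the primary alcohol without touching the aryl bromide or the benzylic centre.

Step 9
Reactants: 15 (3R)-3-(2-bromo-6-methoxyphenyl)butan-1-ol
Product: 16 1-bromo-2-[(2R)-4-chlorobutan-2-yl]-3-methoxybenzene
Conditions: N-chlorosuccinimide, PPh3, CH2Cl2, 0 °C → rt
Reagents that add atoms: N-chlorosuccinimide, O=C1CCC(=O)N1Cl
Why: Appel-type chlorination through the alkoxyphosphonium salt gives the primary chloride (C2) by SN2; it is installed here because a primary alkyl chloride is inert to the zinc/palladium, NBS and low-temperature organolithium steps that follow, so no second hydroxyl protecting group is needed.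

**Assembly and ring closure**

Step 10
Reactants: 9 tert-butyl{[(2R,6S)-7-iodo-2,6-dimethylheptyl]oxy}dimethylsilane; 16 1-bromo-2-[(2R)-4-chlorobutan-2-yl]-3-methoxybenzene
Product: 18 tert-butyl{[(2R,6S)-7-{2-[(2R)-4-chlorobutan-2-yl]-3-methoxyphenyl}-2,6-dimethylheptyl]oxy}dimethylsilane, via alkylzinc iodide 17 (not isolated)
Conditions: 9 (1.3 equiv), Zn dust (activated by 1,2-dibromoethane and Me3SiCl), LiCl, THF, 40 °C; then 16, Pd(OAc)2 (2 mol%), SPhos (4 mol%), THF, rt → 50 °C
Reagents that add atoms: none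
Why: Negishi coupling, in which LiCl-assisted zinc insertion into the primary iodide is followed by coupling with the ortho-substituted aryl bromide under a zerovalent palladium/biarylphosphine catalyst, forms the C8a–C1 bond; the alkyl chloride and silyl ether are inert and the C11 centre, β to zinc, is not affected.

Step 11
Reactants: 18 tert-butyl{[(2R,6S)-7-{2-[(2R)-4-chlorobutan-2-yl]-3-methoxyphenyl}-2,6-dimethylheptyl]oxy}dimethylsilane
Product: 19 {[(2R,6S)-7-{6-bromo-2-[(2R)-4-chlorobutan-2-yl]-3-methoxyphenyl}-2,6-dimethylheptyl]oxy}(tert-butyl)dimethylsilane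
Conditions: N-bromosuccinimide, MeCN, 0 °C → rt, dark
Reagents that add atoms: N-bromosuccinimide, O=C1CCC(=O)N1Br
Why: Electrophilic aromatic bromination with NBS in acetonitrile is para-selective for anisoles, and the position para to the methoxy group is C8, the ortho position C6 being the only, less favoured, alternative.

Step 12
Reactants: 19 {[(2R,6S)-7-{6-bromo-2-[(2R)-4-chlorobutan-2-yl]-3-methoxyphenyl}-2,6-dimethylheptyl]oxy}(tert-butyl)dimethylsilane; 20 N,N-diethylcarbamoyl chloride
Product: 22 2-[(2S,6R)-7-{[tert-butyl(dimethyl)silyl]oxy}-2,6-dimethylheptyl]-3-[(2R)-4-chlorobutan-2-yl]-N,N-diethyl-4-methoxybenzamide, via aryllithium 21 (not isolated)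
Conditions: t-BuLi (2.1 equiv), THF, −78 °C; then 20, −78 °C → rt
Reagents that add atoms: none
Why: Bromine–lithium exchange followed by acylation of the aryllithium with the carbamoyl chloride gives the tertiary benzamide; at −78 °C the exchange outruns any attack on the primary chloride, whose arm sits meta to the metalated carbon and cannot cyclise onto it.

Step 13
Reactants: 22 2-[(2S,6R)-7-{[tert-butyl(dimethyl)silyl]oxy}-2,6-dimethylheptyl]-3-[(2R)-4-chlorobutan-2-yl]-N,N-diethyl-4-methoxybenzamide
Product: 24 (5R,8S)-8-[(2S,6R)-7-{[tert-butyl(dimethyl)silyl]oxy}-6-methylheptan-2-yl]-N,N-diethyl-4-methoxy-5-methyl-5,6,7,8-tetrahydronaphthalene-1-carboxamide, via benzylic organolithium 23 (not isolated)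
Conditions: LiN(iPr)2 (2.5 equiv), THF, −78 → 0 °C
Reagents that add atoms: none
Why: Lithium diisopropylamide, guided by the amide oxygen, removes a proton from the C1 methylene on C8a, the only benzylic position ortho to the C8 carboxamide (the C4 methine is meta to it and the aryl C7–H is not acidic enough for an amide base), and the benzylic organolithium 23 then displaces the primary chloride at C2 in an intramolecular SN2 reaction that forms the C1–C2 bond. The closest known reaction type is lateral lithiation of 2-alkyl N,N-dialkylbenzamides followed by alkylation of the benzylic anion, run here within one molecule. Ring B closes in the 6-exo-tet mode through a half-chair transition state. The new C1 stereocentre is controlled by allylic 1,3-strain from the two peri substituents: the C11 branch turns away from the C8 amide and the C4 methyl away from the C5 methoxy, so both are pseudoaxial, which places them on opposite faces and gives (1S) trans to the existing (4R) centre, while C11 and C15 are spectators. The step needs site selectivity (C1 deprotonation against loss of HCl or attack on the amide) and 1,4-trans diastereoselectivity; the first rests on a hindered non-nucleophilic base with a poor elimination substrate at low temperature, the second on the fully substituted peri positions C5 and C8, which favour the trans isomer both in the ring-closing transition state and at equilibrium.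

**Endgame**

Step 14
Reactants: 24 (5R,8S)-8-[(2S,6R)-7-{[tert-butyl(dimethyl)silyl]oxy}-6-methylheptan-2-yl]-N,N-diethyl-4-methoxy-5-methyl-5,6,7,8-tetrahydronaphthalene-1-carboxamide
Product: 25 (5R,8S)-8-[(2S,6R)-7-{[tert-butyl(dimethyl)silyl]oxy}-6-methylheptan-2-yl]-4-methoxy-5-methyl-5,6,7,8-tetrahydronaphthalene-1-carbaldehyde
Conditions: Cp2Zr(H)Cl (2 equiv), THF, rt; then H2O, silica gel
Reagents that add atoms: none
Why: Reduction of a tertiary amide to the aldehyde with zirconocene chloride hydride (hydride delivery to the amide carbonyl, then collapse with loss of diethylamine on work-up) is selective in the presence of silyl and aryl ethers and stops at the aldehyde oxidation level.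

Step 15
Reactants: 25 (5R,8S)-8-[(2S,6R)-7-{[tert-butyl(dimethyl)silyl]oxy}-6-methylheptan-2-yl]-4-methoxy-5-methyl-5,6,7,8-tetrahydronaphthalene-1-carbaldehyde
Product: 26 (5R,8S)-8-[(2S,6R)-7-{[tert-butyl(dimethyl)silyl]oxy}-6-methylheptan-2-yl]-4-methoxy-5-methyl-5,6,7,8-tetrahydronaphthalene-1-carboxylic acid
Conditions: NaClO2, NaH2PO4, 2-methyl-2-butene, t-BuOH/THF/H2O, 0 °C → rt
Reagents that add atoms: sodium chlorite, [Na+].[O-]Cl=O
Why: Pinnick oxidation converts the hindered aryl aldehyde to the acid under buffered conditions, with 2-methyl-2-butene trapping hypochlorous acid so that the electron-rich ring is not chlorinated.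

Step 16
Reactants: 26 (5R,8S)-8-[(2S,6R)-7-{[tert-butyl(dimethyl)silyl]oxy}-6-methylheptan-2-yl]-4-methoxy-5-methyl-5,6,7,8-tetrahydronaphthalene-1-carboxylic acid
Product: 27 (5R,8S)-4-hydroxy-8-[(2S,6R)-7-hydroxy-6-methylheptan-2-yl]-5-methyl-5,6,7,8-tetrahydronaphthalene-1-carboxylic acid
Conditions: BBr3 (5 equiv), CH2Cl2, −78 → 0 °C; then H2O
Reagents that add atoms: none
Why: Lewis-acid ether cleavage by boron tribromide removes the aryl methyl ether and the silyl ether in one operation (bromide attacks methyl and silicon, not ring or chain carbon), so the stereocentres and the C16–O bond are untouched.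

Step 17
Reactants: 27 (5R,8S)-4-hydroxy-8-[(2S,6R)-7-hydroxy-6-methylheptan-2-yl]-5-methyl-5,6,7,8-tetrahydronaphthalene-1-carboxylic acid
Product: 28 prop-2-en-1-yl (5R,8S)-8-[(2S,6R)-7-hydroxy-6-methylheptan-2-yl]-5-methyl-4-(prop-2-en-1-yloxy)-5,6,7,8-tetrahydronaphthalene-1-carboxylate
Conditions: allyl bromide (2.5 equiv), K2CO3, DMF, rt
Reagents that add atoms: allyl bromide, C=CCBr
Why: Under carbonate only the carboxylate and the phenoxide are formed and O-alkylated (Williamson-type allylation), leaving the C16 primary alcohol as the single free hydroxyl for the next step.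

Step 18
Reactants: 28 prop-2-en-1-yl (5R,8S)-8-[(2S,6R)-7-hydroxy-6-methylheptan-2-yl]-5-methyl-4-(prop-2-en-1-yloxy)-5,6,7,8-tetrahydronaphthalene-1-carboxylate; 29 4-methylpent-3-enoic acid
Product: 30 prop-2-en-1-yl (5R,8S)-5-methyl-8-{(2S,6R)-6-methyl-7-[(4-methylpent-3-enoyl)oxy]heptan-2-yl}-4-(prop-2-en-1-yloxy)-5,6,7,8-tetrahydronaphthalene-1-carboxylate
Conditions: 29 (1.5 equiv), EDC·HCl, DMAP (0.1 equiv), CH2Cl2, 0 °C → rt
Reagents that add atoms: none
Why: Steglich-type carbodiimide esterification of the only free hydroxyl; with catalytic DMAP at low temperature the trisubstituted β,γ-alkene of the acyl group, which is also the more stable isomer, should not move into conjugation.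

Step 19
Reactants: 30 prop-2-en-1-yl (5R,8S)-5-methyl-8-{(2S,6R)-6-methyl-7-[(4-methylpent-3-enoyl)oxy]heptan-2-yl}-4-(prop-2-en-1-yloxy)-5,6,7,8-tetrahydronaphthalene-1-carboxylate
Product: 31 (5R,8S)-4-hydroxy-5-methyl-8-{(2S,6R)-6-methyl-7-[(4-methylpent-3-enoyl)oxy]heptan-2-yl}-5,6,7,8-tetrahydronaphthalene-1-carboxylic acid (target)
Conditions: Pd(PPh3)4 (5 mol%), morpholine (10 equiv), THF, rt; then dilute aq. citric acid
Reagents that add atoms: none
Why: Tsuji–Trost deallylation, in which zerovalent palladium ionises the allyl ester and the allyl aryl ether to π-allyl complexes that morpholine intercepts, is too mild to touch the saturated C16 ester or to isomerise its alkene.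

**Compound list**

1 | (S)-3-bromo-2-methylpropan-1-ol | OC[C@H](C)CBr | starting material
2 | (S)-(3-bromo-2-methylpropoxy)(tert-butyl)dimethylsilane | CC(C)(C)[Si](C)(C)OC[C@H](C)CBr | intermediate
3 | [(2S)-3-{[tert-butyl(dimethyl)silyl]oxy}-2-methylpropyl]triphenylphosphonium bromide | CC(C)(C)[Si](C)(C)OC[C@H](C)C[P+](c1ccccc1)(c1ccccc1)c1ccccc1.[Br-] | intermediate
4 | (S)-3-methyl-γ-butyrolactone, (4S)-4-methyloxolan-2-one | O=C1C[C@H](C)CO1 | starting material
5 | (4S)-4-methyloxolan-2-ol (lactol, both anomers) | OC1C[C@H](C)CO1 | intermediate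
6 | {(2S)-3-{[tert-butyl(dimethyl)silyl]oxy}-2-methylpropylidene}triphenylphosphorane (ylide) | CC(C)(C)[Si](C)(C)OC[C@H](C)C=P(c1ccccc1)(c1ccccc1)c1ccccc1 | intermediate
7 | (2S,4Z,6R)-7-{[tert-butyl(dimethyl)silyl]oxy}-2,6-dimethylhept-4-en-1-ol | CC(C)(C)[Si](C)(C)OC[C@H](C)/C=C\C[C@H](C)CO | intermediate
8 | (2S,6R)-7-{[tert-butyl(dimethyl)silyl]oxy}-2,6-dimethylheptan-1-ol | CC(C)(C)[Si](C)(C)OC[C@H](C)CCC[C@H](C)CO | intermediate
9 | tert-butyl{[(2R,6S)-7-iodo-2,6-dimethylheptyl]oxy}dimethylsilane | CC(C)(C)[Si](C)(C)OC[C@H](C)CCC[C@H](C)CI | intermediate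
10 | 3-bromoanisole | COc1cccc(Br)c1 | starting material
11 | (S)-β-butyrolactone, (4S)-4-methyloxetan-2-one | C[C@H]1CC(=O)O1 | starting material
12 | (2-bromo-6-methoxyphenyl)lithium | COc1cccc(Br)c1[Li] | intermediate
13 | (2-bromo-6-methoxyphenyl)magnesium bromide | COc1cccc(Br)c1[Mg]Br | intermediate
14 | (3R)-3-(2-bromo-6-methoxyphenyl)butanoic acid | COc1cccc(Br)c1[C@H](C)CC(=O)O | intermediate
15 | (3R)-3-(2-bromo-6-methoxyphenyl)butan-1-ol | COc1cccc(Br)c1[C@H](C)CCO | intermediate
16 | 1-bromo-2-[(2R)-4-chlorobutan-2-yl]-3-methoxybenzene | COc1cccc(Br)c1[C@H](C)CCCl | intermediate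
17 | {(2S,6R)-7-{[tert-butyl(dimethyl)silyl]oxy}-2,6-dimethylheptyl}zinc iodide | CC(C)(C)[Si](C)(C)OC[C@H](C)CCC[C@H](C)C[Zn]I | intermediate
18 | tert-butyl{[(2R,6S)-7-{2-[(2R)-4-chlorobutan-2-yl]-3-methoxyphenyl}-2,6-dimethylheptyl]oxy}dimethylsilane | CC(C)(C)[Si](C)(C)OC[C@H](C)CCC[C@H](C)Cc1cccc(OC)c1[C@H](C)CCCl | intermediate
19 | {[(2R,6S)-7-{6-bromo-2-[(2R)-4-chlorobutan-2-yl]-3-methoxyphenyl}-2,6-dimethylheptyl]oxy}(tert-butyl)dimethylsilane | CC(C)(C)[Si](C)(C)OC[C@H](C)CCC[C@H](C)Cc1c(Br)ccc(OC)c1[C@H](C)CCCl | intermediate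
20 | N,N-diethylcarbamoyl chloride | CCN(CC)C(Cl)=O | starting material
21 | aryllithium from 19 (lithium in place of bromine at C8) | CC(C)(C)[Si](C)(C)OC[C@H](C)CCC[C@H](C)Cc1c([Li])ccc(OC)c1[C@H](C)CCCl | intermediate
22 | 2-[(2S,6R)-7-{[tert-butyl(dimethyl)silyl]oxy}-2,6-dimethylheptyl]-3-[(2R)-4-chlorobutan-2-yl]-N,N-diethyl-4-methoxybenzamide | CC(C)(C)[Si](C)(C)OC[C@H](C)CCC[C@H](C)Cc1c(C(=O)N(CC)CC)ccc(OC)c1[C@H](C)CCCl | intermediate
23 | C1-lithiated 22 (benzylic organolithium, lithiated carbon configurationally labile) | CC(C)(C)[Si](C)(C)OC[C@H](C)CCC[C@H](C)C([Li])c1c(C(=O)N(CC)CC)ccc(OC)c1[C@H](C)CCCl | intermediate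
24 | (5R,8S)-8-[(2S,6R)-7-{[tert-butyl(dimethyl)silyl]oxy}-6-methylheptan-2-yl]-N,N-diethyl-4-methoxy-5-methyl-5,6,7,8-tetrahydronaphthalene-1-carboxamide | CC(C)(C)[Si](C)(C)OC[C@H](C)CCC[C@H](C)[C@@H]1CC[C@@H](C)c2c(OC)ccc(C(=O)N(CC)CC)c21 | intermediate
25 | (5R,8S)-8-[(2S,6R)-7-{[tert-butyl(dimethyl)silyl]oxy}-6-methylheptan-2-yl]-4-methoxy-5-methyl-5,6,7,8-tetrahydronaphthalene-1-carbaldehyde | CC(C)(C)[Si](C)(C)OC[C@H](C)CCC[C@H](C)[C@@H]1CC[C@@H](C)c2c(OC)ccc(C=O)c21 | intermediate
26 | (5R,8S)-8-[(2S,6R)-7-{[tert-butyl(dimethyl)silyl]oxy}-6-methylheptan-2-yl]-4-methoxy-5-methyl-5,6,7,8-tetrahydronaphthalene-1-carboxylic acid | CC(C)(C)[Si](C)(C)OC[C@H](C)CCC[C@H](C)[C@@H]1CC[C@@H](C)c2c(OC)ccc(C(=O)O)c21 | intermediate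
27 | (5R,8S)-4-hydroxy-8-[(2S,6R)-7-hydroxy-6-methylheptan-2-yl]-5-methyl-5,6,7,8-tetrahydronaphthalene-1-carboxylic acid | OC[C@H](C)CCC[C@H](C)[C@@H]1CC[C@@H](C)c2c(O)ccc(C(=O)O)c21 | intermediate
28 | prop-2-en-1-yl (5R,8S)-8-[(2S,6R)-7-hydroxy-6-methylheptan-2-yl]-5-methyl-4-(prop-2-en-1-yloxy)-5,6,7,8-tetrahydronaphthalene-1-carboxylate | OC[C@H](C)CCC[C@H](C)[C@@H]1CC[C@@H](C)c2c(OCC=C)ccc(C(=O)OCC=C)c21 | intermediate
29 | 4-methylpent-3-enoic acid | CC(C)=CCC(=O)O | starting material
30 | prop-2-en-1-yl (5R,8S)-5-methyl-8-{(2S,6R)-6-methyl-7-[(4-methylpent-3-enoyl)oxy]heptan-2-yl}-4-(prop-2-en-1-yloxy)-5,6,7,8-tetrahydronaphthalene-1-carboxylate | CC(C)=CCC(=O)OC[C@H](C)CCC[C@H](C)[C@@H]1CC[C@@H](C)c2c(OCC=C)ccc(C(=O)OCC=C)c21 | intermediate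
31 | (5R,8S)-4-hydroxy-5-methyl-8-{(2S,6R)-6-methyl-7-[(4-methylpent-3-enoyl)oxy]heptan-2-yl}-5,6,7,8-tetrahydronaphthalene-1-carboxylic acid | CC(C)=CCC(=O)OC[C@H](C)CCC[C@H](C)[C@@H]1CC[C@@H](C)c2c(O)ccc(C(=O)O)c21 | target

**Step count**

Total: 19 steps. Longest linear sequence: 15 steps (steps 1, 2, 4, 5, 6 and 10–19, from 1).

**Steps most likely to fail, with fallbacks**

1. Step 13 (ring closure). What may go wrong: deprotonation of the hindered secondary benzylic C1 position by the amide base may be incomplete, so that base-induced loss of HCl from the chlorobutyl arm competes with ring closure. The fallback changes the anion type and the way the carboxyl is unmasked. From bromide 19, bromine–lithium exchange as in step 12 (aryllithium 21) and capture with ethyl isocyanate would give the N-ethyl secondary amide F1. Two equivalents of n-BuLi (THF, −78 → 0 °C) would form the N,C-dilithio species F2, whose amidate resists nucleophiles and so permits an alkyllithium base. Its benzylic carbon would close ring B under the same peri-strain control to the N-ethyl tetralin carboxamide F3. Boc2O/DMAP (MeCN) would give the N-Boc imide F4, and LiOH/H2O2 (THF/H2O, 0 °C) would cleave the activated acyl–nitrogen bond to acid 26, where the route is rejoined; steps 14 and 15 are then not needed.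

2. Step 7 (lactone opening). What may go wrong: transfer of the doubly ortho-substituted aryl group from copper to the secondary lactone carbon may be slow, leaving time for the ortho-bromo aryl metal to lose metal bromide (aryne formation) or for attack at the lactone carbonyl. The fallback builds C4 by auxiliary-controlled conjugate methylation instead. From 10, lithiation as in step 7 (aryllithium 12) and quenching with DMF would give 2-bromo-6-methoxybenzaldehyde F5. Knoevenagel–Doebner condensation with malonic acid (pyridine, piperidine, 90 °C) would give (2E)-3-(2-bromo-6-methoxyphenyl)prop-2-enoic acid F6. DCC/DMAP coupling with (R)-4-phenyl-1,3-oxazolidin-2-one would give the enoyl imide F7. MeMgBr/CuBr·SMe2 (THF/Me2S, −40 → −10 °C) should add methyl to the face of the magnesium-chelated s-cis imide opposite the 4-phenyl group, giving the (3R)-3-arylbutanoyl imide F8. LiBH4 (THF, MeOH 1 equiv, 0 °C) would release alcohol 15 and the auxiliary; the route is rejoined at 15 and step 8 is not needed.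

3. Step 14 (amide to aldehyde). What may go wrong: the amide carbonyl, twisted and screened by the peri C1 substituent, may be hydrozirconated slowly, so that reagent decomposition or over-reduction takes over. The fallback over-reduces and re-oxidises. From 24, LiH2NBH3 (THF, 0 °C → rt) would reduce the tertiary amide to the benzylic alcohol F9 with loss of diethylamine, and MnO2 (CH2Cl2, rt) would oxidise it to aldehyde 25, where the route is rejoined.

**Further compounds**

F1 | step 13 | 2-[(2S,6R)-7-{[tert-butyl(dimethyl)silyl]oxy}-2,6-dimethylheptyl]-3-[(2R)-4-chlorobutan-2-yl]-N-ethyl-4-methoxybenzamide | CC(C)(C)[Si](C)(C)OC[C@H](C)CCC[C@H](C)Cc1c(C(=O)NCC)ccc(OC)c1[C@H](C)CCCl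
F2 | step 13 | N,C1-dilithio derivative of F1 | CC(C)(C)[Si](C)(C)OC[C@H](C)CCC[C@H](C)C([Li])c1c(C(=O)N([Li])CC)ccc(OC)c1[C@H](C)CCCl
F3 | step 13 | (5R,8S)-8-[(2S,6R)-7-{[tert-butyl(dimethyl)silyl]oxy}-6-methylheptan-2-yl]-N-ethyl-4-methoxy-5-methyl-5,6,7,8-tetrahydronaphthalene-1-carboxamide | CC(C)(C)[Si](C)(C)OC[C@H](C)CCC[C@H](C)[C@@H]1CC[C@@H](C)c2c(OC)ccc(C(=O)NCC)c21
F4 | step 13 | tert-butyl N-ethyl-N-{[(5R,8S)-8-[(2S,6R)-7-{[tert-butyl(dimethyl)silyl]oxy}-6-methylheptan-2-yl]-4-methoxy-5-methyl-5,6,7,8-tetrahydronaphthalen-1-yl]carbonyl}carbamate | CC(C)(C)[Si](C)(C)OC[C@H](C)CCC[C@H](C)[C@@H]1CC[C@@H](C)c2c(OC)ccc(C(=O)N(CC)C(=O)OC(C)(C)C)c21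
F5 | step 7 | 2-bromo-6-methoxybenzaldehyde | COc1cccc(Br)c1C=O
F6 | step 7 | (2E)-3-(2-bromo-6-methoxyphenyl)prop-2-enoic acid | COc1cccc(Br)c1/C=C/C(=O)O
F7 | step 7 | (4R)-3-[(2E)-3-(2-bromo-6-methoxyphenyl)prop-2-enoyl]-4-phenyl-1,3-oxazolidin-2-one | COc1cccc(Br)c1/C=C/C(=O)N1[C@H](c2ccccc2)COC1=O
F8 | step 7 | (4R)-3-[(3R)-3-(2-bromo-6-methoxyphenyl)butanoyl]-4-phenyl-1,3-oxazolidin-2-one | COc1cccc(Br)c1[C@H](C)CC(=O)N1[C@H](c2ccccc2)COC1=O
F9 | step 14 | [(5R,8S)-8-[(2S,6R)-7-{[tert-butyl(dimethyl)silyl]oxy}-6-methylheptan-2-yl]-4-methoxy-5-methyl-5,6,7,8-tetrahydronaphthalen-1-yl]methanol | CC(C)(C)[Si](C)(C)OC[C@H](C)CCC[C@H](C)[C@@H]1CC[C@@H](C)c2c(OC)ccc(CO)c21
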